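The synthesis rests on cutting ring A of the cis-decalin at C3–C4 and C5–C10, which unravels both rings into one acyclic triene. A single thermal intramolecular Diels–Alder reaction closes ring A and, through the C6–C9 tether, ring B. It exploits the four contiguous stereocentres C3, C4, C5 and C10 of ring A, whose 3,4-trans, 4,5-cis, cis-fused pattern is the imprint of one ester-exo transition state. The precursor joins an (E)-β-methyl enoate (C4=C5) through C6, C7, a C8 dioxolane and an (R)-C9 PMB ether to an (E,E)-1-silyloxydiene (C10–C1–C2–C3). A bulky triisopropylsilyl group is chosen to disfavour the ester-endo mode and to outlast later acid.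

Key step: step 9

Remark on numbering: the eremophilane numbering of the target (C1–C15) is used for every intermediate. β is the face of the C5 methyl group and α is the opposite face.
Remark on configuration: the target is 3α-angelate, 4β-methyl, 5β-methyl, 7β-isopropenyl, 9β-senecioate, 10β-H, that is (3R,4R,5R,7R,9R,10S). In the chair–chair conformer with the C5 methyl axial on ring A every other substituent is equatorial, so C7 and C9, both α to the C8 ketone, hold their more stable orientation.
Assumption: the sense of induction in step 1 is taken from the behaviour of aromatic aldehydes under this catalyst. The configuration of 4 would be confirmed by MTPA ester analysis before going on.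

Step 1
Reactants: 1 5-methylfurfural; 2 allylboronic acid pinacol ester
Product: 4 (R)-1-(5-methylfuran-2-yl)but-3-en-1-ol, via pinacol borate ester 3 (not isolated)
Conditions: (R)-3,3'-bis(2,4,6-triisopropylphenyl)-1,1'-binaphthyl-2,2'-diyl hydrogen phosphate (5 mol %), PhMe, −30 °C; aq NaHCO3 work-up
Reagents that add atoms: allylboronic acid pinacol ester 2, C=CCB1OC(C)(C)C(C)(C)O1
Why: Chiral-phosphoric-acid-catalysed allylboration through a closed chair transition state, in which the catalyst bound to the boronate oxygen should leave the Re face of the aldehyde open and so set C9 as R.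

Step 2
Reactants: 4 (R)-1-(5-methylfuran-2-yl)but-3-en-1-ol
Product: 5 2-[(1R)-1-[(4-methoxybenzyl)oxy]but-3-en-1-yl]-5-methylfuran
Conditions: NaH, 4-methoxybenzyl chloride, Bu4NI (cat.), THF–DMF, 0 °C → rt
Reagents that add atoms: 4-methoxybenzyl chloride, COc1ccc(CCl)cc1
Why: Williamson ether synthesis at oxygen leaves the C9–O bond and its configuration untouched and installs a group that can later be removed oxidatively beside a silyl ether and an alkene.

Step 3
Reactants: 5 2-[(1R)-1-[(4-methoxybenzyl)oxy]but-3-en-1-yl]-5-methylfuran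
Product: 7 (6R)-6-[(4-methoxybenzyl)oxy]non-8-ene-2,5-dione, via (Z)-enedione 6 (not isolated)
Conditions: NBS, NaHCO3, acetone–H2O, −15 °C; then AcOH, Zn dust, 0 °C → rt
Reagents that add atoms: water, O
Why: Oxidative furan ring opening (bromonium attack on the most electron-rich π system, capture by water, collapse to the cis-enedione) followed by dissolving-metal conjugate reduction unmasks the C5/C8 1,4-diketone, while the monosubstituted alkene, the anisyl ring and C9 should stay untouched.

Step 4
Reactants: 7 (6R)-6-[(4-methoxybenzyl)oxy]non-8-ene-2,5-dione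
Product: 8 2-[(1R)-1-[(4-methoxybenzyl)oxy]but-3-en-1-yl]-2-[2-(2-methyl-1,3-dioxolan-2-yl)ethyl]-1,3-dioxolane
Conditions: Me3SiOCH2CH2OSiMe3 (4 equiv), Me3SiOTf (10 mol %), CH2Cl2, −78 → −20 °C; pyridine quench
Reagents that add atoms: 1,2-bis(trimethylsilyloxy)ethane, C[Si](C)(C)OCCO[Si](C)(C)C
Why: Noyori ketalisation is aprotic, cold and driven by siloxane formation, so even the hindered, inductively deactivated C8 carbonyl should be masked without enolisation at C9 or Paal–Knorr reversion to the furan.

Step 5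
Reactants: 8 2-[(1R)-1-[(4-methoxybenzyl)oxy]but-3-en-1-yl]-2-[2-(2-methyl-1,3-dioxolan-2-yl)ethyl]-1,3-dioxolane
Product: 9 4-{2-[(1R)-1-[(4-methoxybenzyl)oxy]but-3-en-1-yl]-1,3-dioxolan-2-yl}butan-2-one
Conditions: pyridinium p-toluenesulfonate (0.2 equiv), acetone–H2O (20:1), rt
Reagents that add atoms: water, O
Why: Chemoselective ketal hydrolysis, since the rate-limiting oxocarbenium ion forms far more easily at the unhindered C5 than at C8, where the neighbouring C9 oxygen destabilises the cation and the branched chain shields it.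

Step 6
Reactants: 9 4-{2-[(1R)-1-[(4-methoxybenzyl)oxy]but-3-en-1-yl]-1,3-dioxolan-2-yl}butan-2-one; 10 trimethyl phosphonoacetate
Product: 11 methyl (2E)-5-{2-[(1R)-1-[(4-methoxybenzyl)oxy]but-3-en-1-yl]-1,3-dioxolan-2-yl}-3-methylpent-2-enoate
Conditions: (MeO)2P(O)CH2CO2Me, NaH, THF, 0 → 50 °C; chromatographic removal of the Z isomer
Reagents that add atoms: trimethyl phosphonoacetate 10, COC(=O)CP(=O)(OC)OC
Why: Horner–Wadsworth–Emmons olefination under reversible addition places the ester trans to the longer C6 chain, and with C8 masked there is only one carbonyl to react, no 1,4-diketone aldol and no acidic hydrogen at C9.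

Step 7
Reactants: 11 methyl (2E)-5-{2-[(1R)-1-[(4-methoxybenzyl)oxy]but-3-en-1-yl]-1,3-dioxolan-2-yl}-3-methylpent-2-enoate; 12 (E)-but-2-enal
Product: 13 methyl (2E)-5-{2-[(1R,3E)-1-[(4-methoxybenzyl)oxy]-5-oxopent-3-en-1-yl]-1,3-dioxolan-2-yl}-3-methylpent-2-enoate
Conditions: (E)-but-2-enal (5 equiv), second-generation Hoveyda–Grubbs catalyst (3 mol %), CH2Cl2, 40 °C
Reagents that add atoms: (E)-but-2-enal 12, C/C=C/C=O
Why: Olefin cross-metathesis between a reactive terminal alkene and an electron-poor partner is E-selective and leaves the trisubstituted enoate alone, adding C3 as the aldehyde carbon.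

Step 8
Reactants: 13 methyl (2E)-5-{2-[(1R,3E)-1-[(4-methoxybenzyl)oxy]-5-oxopent-3-en-1-yl]-1,3-dioxolan-2-yl}-3-methylpent-2-enoate
Product: 14 methyl (2E)-5-{2-[(1R,2E,4E)-1-[(4-methoxybenzyl)oxy]-5-[(triisopropylsilyl)oxy]penta-2,4-dien-1-yl]-1,3-dioxolan-2-yl}-3-methylpent-2-enoate
Conditions: i-Pr3SiOTf (1.2 equiv), Et3N (2.5 equiv), CH2Cl2, −78 → 0 °C; Et3N-deactivated silica
Reagents that add atoms: triisopropylsilyl trifluoromethanesulfonate, CC(C)[Si](OS(=O)(=O)C(F)(F)F)(C(C)C)C(C)C
Why: Soft enolisation (O-silylation of the s-trans enal, then γ-deprotonation at C10) should give the (E)-enol ether, with the branched C9 substituent turned away to give the (E)-C10=C1 bond, while excess amine keeps the deactivated ketal and the PMB ether safe.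

Step 9
Reactants: 14 methyl (2E)-5-{2-[(1R,2E,4E)-1-[(4-methoxybenzyl)oxy]-5-[(triisopropylsilyl)oxy]penta-2,4-dien-1-yl]-1,3-dioxolan-2-yl}-3-methylpent-2-enoate
Product: 15 methyl 8,8-(ethylenedioxy)-9β-[(4-methoxybenzyl)oxy]-3α-[(triisopropylsilyl)oxy]-11,12,13-trinor-10βH-eremophil-1-en-15-oate (cis-fused; 4β-CO2Me, 5β-CH3)
Conditions: PhMe (0.01 M), 2,6-di-tert-butyl-4-methylphenol (cat.), base-washed sealed tube, 180 °C
Reagents that add atoms: none
Why: Concerted, asynchronous, suprafacial [4+2] cycloaddition of normal electron demand, whose closest known type is the thermal intramolecular Diels–Alder reaction of 1,7,9-decatrienoates; polarity and tether agree in joining the nucleophilic diene terminus C10 to the enoate β-carbon C5 and the oxygenated terminus C3 to the ester-bearing C4. Ring A closes as the six-membered cycloadduct ring (C10, C1, C2, C3, C4, C5), and ring B closes in the fused mode as the six-membered ring made of the tether C6–C9 and the new C5–C10 bond. The (E,E)-diene geometry puts the C3 oxygen and the C10–C9 bond cis on ring A, and the (E)-enoate geometry puts the C4 ester and the C5 methyl cis. The tether-endo, ester-exo transition state links these two pairs so that the C5 methyl and C10–H share one face (cis fusion) and C3–O and C4–CO2Me are trans; it keeps the C5 methyl equatorial on the chair-like nascent ring B and the ester away from the triisopropylsilyloxy group, whereas the ester-endo mode needs an axial methyl lying under the diene and a crowded cis ester/silyloxy pair. The absolute sense comes from C9, whose PMB ether must be equatorial on nascent ring B because an axial ether would clash 1,3-diaxially with C4, while the axial dioxolane oxygen at C8 penalises the other chair with an axial diene, so only one diene face is open. The step thus needs exo over endo selectivity and one diene face, and it is run by heat alone, since a Lewis acid would favour the endo mode and cleave the dienol ether.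

Step 10
Reactants: 15 cycloadduct (Δ1, 4β-CO2Me)
Product: 16 methyl 8,8-(ethylenedioxy)-9β-[(4-methoxybenzyl)oxy]-3α-[(triisopropylsilyl)oxy]-11,12,13-trinor-10βH-eremophilan-15-oate
Conditions: H2 (1 atm), Pd/C, pyridine (0.5 equiv), EtOAc, rt
Reagents that add atoms: none
Why: Heterogeneous catalytic hydrogenation of the cis-disubstituted C1=C2 alkene creates no stereocentre, and pyridine poisons the palladium surface toward benzylic C–O hydrogenolysis so that the PMB and allylic silyl ethers should stay.

Step 11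
Reactants: 16 saturated 4β-methyl ester
Product: 17 8,8-(ethylenedioxy)-9β-[(4-methoxybenzyl)oxy]-3α-[(triisopropylsilyl)oxy]-11,12,13-trinor-10βH-eremophilan-15-ol
Conditions: LiAlH4, THF, 0 °C → rt
Reagents that add atoms: none
Why: Hydride reduction of the ester to the primary alcohol leaves the ketal, the ethers and C4 untouched, and the bulky silyl group is slow to migrate to the new alkoxide.

Step 12
Reactants: 17 primary alcohol (C15–OH)
Product: 18 15-methanesulfonate of 17
Conditions: MsCl, Et3N, CH2Cl2, 0 °C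
Reagents that add atoms: methanesulfonyl chloride, CS(=O)(=O)Cl
Why: Sulfonate ester formation activates the only free hydroxyl group for displacement.

Step 13
Reactants: 18 15-methanesulfonate
Product: 19 8,8-(ethylenedioxy)-9β-[(4-methoxybenzyl)oxy]-3α-[(triisopropylsilyl)oxy]-11,12,13-trinor-10βH-eremophilane (4β-CH3, 5β-CH3)
Conditions: LiEt3BH (5 equiv), THF, reflux
Reagents that add atoms: none
Why: SN2 hydride displacement of a primary, β-branched mesylate by the strongly nucleophilic borohydride turns C15 into the C4 methyl group without touching a stereocentre.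

Step 14
Reactants: 19 C8 dioxolane
Product: 20 9β-[(4-methoxybenzyl)oxy]-3α-[(triisopropylsilyl)oxy]-11,12,13-trinor-10βH-eremophilan-8-one
Conditions: TsOH·H2O (0.3 equiv), acetone–H2O (10:1), reflux
Reagents that add atoms: water, O
Why: Acid-catalysed ketal hydrolysis with acetone as glycol acceptor needs these firmer conditions because the C9 oxygen retards ionisation; the triisopropylsilyl and PMB ethers tolerate them, and the equatorial C9 ether is already the more stable epimer.

Step 15
Reactants: 20 C8 ketone; 21 acetone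
Product: 24 11-hydroxy-9β-[(4-methoxybenzyl)oxy]-3α-[(triisopropylsilyl)oxy]-10βH-eremophilan-8-one (7β side chain), via lithium enolate 22 (not isolated), via chlorozinc enolate 23 (not isolated)
Conditions: LiN(i-Pr)2, THF, −78 °C; ZnCl2; acetone, −78 → −40 °C; aq NH4Cl
Reagents that add atoms: acetone 21, CC(C)=O
Why: Directed aldol addition: kinetic deprotonation takes the less hindered C7 methylene rather than the tertiary, alkoxy-bearing C9, zinc holds the aldolate as a chelate, and acetone approaches the convex β face (ring A folds under the α face), so C7 is set with an equatorial side chain, which is also the thermodynamic outcome of this reversible addition.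

Step 16
Reactants: 24 tertiary aldol
Product: 25 9β-[(4-methoxybenzyl)oxy]-3α-[(triisopropylsilyl)oxy]-10βH-eremophil-11-en-8-one (7β-isopropenyl)
Conditions: SOCl2, pyridine, −20 → 0 °C
Reagents that add atoms: none
Why: Dehydration through the chlorosulfite (E2 elimination), in which pyridine should remove one of the six exposed methyl hydrogens faster than the single hindered C7 hydrogen at low temperature, giving the isopropenyl group and leaving C7 as set.

Step 17
Reactants: 25 C9 PMB ether
Product: 26 9β-hydroxy-3α-[(triisopropylsilyl)oxy]-10βH-eremophil-11-en-8-one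
Conditions: DDQ, CH2Cl2–pH 7 buffer, 0 °C
Reagents that add atoms: none
Why: Oxidative PMB cleavage by hydride transfer from the electron-rich benzylic position to the quinone proceeds under neutral conditions that spare the silyl ether, the 1,1-disubstituted alkene and the epimerisable centres.

Step 18
Reactants: 26 C9 alcohol; 27 3-methylbut-2-enoyl chloride
Product: 28 9β-(3-methylbut-2-enoyloxy)-3α-[(triisopropylsilyl)oxy]-10βH-eremophil-11-en-8-one
Conditions: 3-methylbut-2-enoyl chloride, pyridine, 4-(dimethylamino)pyridine (cat.), CH2Cl2, 0 °C → rt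
Reagents that add atoms: 3-methylbut-2-enoyl chloride 27, CC(C)=CC(=O)Cl
Why: Nucleophile-catalysed acylation of the only free hydroxyl group, with the weak base pyridine chosen so that neither the acyl chloride deconjugates through a vinylketene nor the isopropenyl ketone conjugates.

Step 19
Reactants: 28 C3 silyl ether
Product: 29 3α-hydroxy-9β-(3-methylbut-2-enoyloxy)-10βH-eremophil-11-en-8-one
Conditions: HF·pyridine, THF, 0 °C → rt
Reagents that add atoms: none
Why: Fluoride-driven desilylation in a mildly acidic medium avoids the basic conditions that could move the acyl group or conjugate the β,γ-unsaturated ketone.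

Step 20
Reactants: 29 C3 alcohol; 30 angelic acid
Product: 31 3α-angeloyloxy-9β-senecioyloxy-10βH-eremophil-11-en-8-one, (3R,4R,5R,7R,9R,10S), CNP0375730.2
Conditions: angelic acid, 2,4,6-trichlorobenzoyl chloride, Et3N, PhMe, rt; then 29, 80 °C
Reagents that add atoms: angelic acid 30, C/C=C(/C)C(=O)O
Why: Yamaguchi-type mixed-anhydride esterification without a nucleophilic catalyst acylates the equatorial C3 hydroxyl with retention at C3 and avoids the addition–elimination pathway that turns angelates into tiglates, which is why this ester is installed last.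

Compound list
1 | 5-methylfurfural | Cc1ccc(C=O)o1 | starting material
2 | allylboronic acid pinacol ester | C=CCB1OC(C)(C)C(C)(C)O1 | starting material
3 | pinacol borate ester of 4 (C9 R) | C=CC[C@@H](OB1OC(C)(C)C(C)(C)O1)c1ccc(C)o1 | intermediate
4 | (R)-1-(5-methylfuran-2-yl)but-3-en-1-ol | C=CC[C@@H](O)c1ccc(C)o1 | intermediate
5 | 2-[(1R)-1-[(4-methoxybenzyl)oxy]but-3-en-1-yl]-5-methylfuran | C=CC[C@@H](OCc1ccc(OC)cc1)c1ccc(C)o1 | intermediate
6 | (3Z,6R)-6-[(4-methoxybenzyl)oxy]nona-3,8-diene-2,5-dione | C=CC[C@@H](OCc1ccc(OC)cc1)C(=O)/C=C\C(C)=O | intermediate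
7 | (6R)-6-[(4-methoxybenzyl)oxy]non-8-ene-2,5-dione | C=CC[C@@H](OCc1ccc(OC)cc1)C(=O)CCC(C)=O | intermediate
8 | bis(ethylene ketal) of 7 | C=CC[C@@H](OCc1ccc(OC)cc1)C1(CCC2(C)OCCO2)OCCO1 | intermediate
9 | 4-{2-[(1R)-1-[(4-methoxybenzyl)oxy]but-3-en-1-yl]-1,3-dioxolan-2-yl}butan-2-one | C=CC[C@@H](OCc1ccc(OC)cc1)C1(CCC(C)=O)OCCO1 | intermediate
10 | trimethyl phosphonoacetate | COC(=O)CP(=O)(OC)OC | starting material
11 | methyl (2E)-5-{2-[(1R)-1-[(4-methoxybenzyl)oxy]but-3-en-1-yl]-1,3-dioxolan-2-yl}-3-methylpent-2-enoate | COC(=O)/C=C(\C)CCC1(OCCO1)[C@H](OCc1ccc(OC)cc1)CC=C | intermediate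
12 | (E)-but-2-enal | C/C=C/C=O | starting material
13 | methyl (2E)-5-{2-[(1R,3E)-1-[(4-methoxybenzyl)oxy]-5-oxopent-3-en-1-yl]-1,3-dioxolan-2-yl}-3-methylpent-2-enoate | COC(=O)/C=C(\C)CCC1(OCCO1)[C@H](OCc1ccc(OC)cc1)C/C=C/C=O | intermediate
14 | methyl (2E)-5-{2-[(1R,2E,4E)-1-[(4-methoxybenzyl)oxy]-5-[(triisopropylsilyl)oxy]penta-2,4-dien-1-yl]-1,3-dioxolan-2-yl}-3-methylpent-2-enoate | COC(=O)/C=C(\C)CCC1(OCCO1)[C@H](OCc1ccc(OC)cc1)/C=C/C=C/O[Si](C(C)C)(C(C)C)C(C)C | intermediate
15 | cis-fused cycloadduct (Δ1, 3α-OTIPS, 4β-CO2Me, 5β-CH3, 10β-H, C8 dioxolane, 9β-OPMB) | C1C[C@@]2(C)[C@H](C=C[C@@H](O[Si](C(C)C)(C(C)C)C(C)C)[C@@H]2C(=O)OC)[C@@H](OCc3ccc(OC)cc3)C14OCCO4 | intermediate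
16 | 1,2-dihydro derivative of 15 | C1C[C@@]2(C)[C@H](CC[C@@H](O[Si](C(C)C)(C(C)C)C(C)C)[C@@H]2C(=O)OC)[C@@H](OCc3ccc(OC)cc3)C14OCCO4 | intermediate
17 | C15 primary alcohol | C1C[C@@]2(C)[C@H](CC[C@@H](O[Si](C(C)C)(C(C)C)C(C)C)[C@@H]2CO)[C@@H](OCc3ccc(OC)cc3)C14OCCO4 | intermediate
18 | C15 methanesulfonate | C1C[C@@]2(C)[C@H](CC[C@@H](O[Si](C(C)C)(C(C)C)C(C)C)[C@@H]2COS(C)(=O)=O)[C@@H](OCc3ccc(OC)cc3)C14OCCO4 | intermediate
19 | 4β-methyl C8 dioxolane | C1C[C@@]2(C)[C@H](CC[C@@H](O[Si](C(C)C)(C(C)C)C(C)C)[C@@H]2C)[C@@H](OCc3ccc(OC)cc3)C14OCCO4 | intermediate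
20 | C8 ketone (9β-OPMB, 3α-OTIPS) | C1C[C@@]2(C)[C@H](CC[C@@H](O[Si](C(C)C)(C(C)C)C(C)C)[C@@H]2C)[C@@H](OCc3ccc(OC)cc3)C1=O | intermediate
21 | acetone | CC(C)=O | starting material
22 | lithium C7=C8 enolate of 20 | C=1C[C@@]2(C)[C@H](CC[C@@H](O[Si](C(C)C)(C(C)C)C(C)C)[C@@H]2C)[C@@H](OCc3ccc(OC)cc3)C=1[O-].[Li+] | intermediate
23 | chlorozinc C7=C8 enolate of 20 | C=1C[C@@]2(C)[C@H](CC[C@@H](O[Si](C(C)C)(C(C)C)C(C)C)[C@@H]2C)[C@@H](OCc3ccc(OC)cc3)C=1O[Zn]Cl | intermediate
24 | 7β-(2-hydroxypropan-2-yl) ketone | CC(C)(O)[C@H]1C[C@@]2(C)[C@H](CC[C@@H](O[Si](C(C)C)(C(C)C)C(C)C)[C@@H]2C)[C@@H](OCc3ccc(OC)cc3)C1=O | intermediate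
25 | 7β-isopropenyl ketone (9β-OPMB, 3α-OTIPS) | C=C(C)[C@H]1C[C@@]2(C)[C@H](CC[C@@H](O[Si](C(C)C)(C(C)C)C(C)C)[C@@H]2C)[C@@H](OCc3ccc(OC)cc3)C1=O | intermediate
26 | 9β-hydroxy ketone | C=C(C)[C@H]1C[C@@]2(C)[C@H](CC[C@@H](O[Si](C(C)C)(C(C)C)C(C)C)[C@@H]2C)[C@@H](O)C1=O | intermediate
27 | 3-methylbut-2-enoyl chloride | CC(C)=CC(=O)Cl | starting material
28 | 9β-senecioate, 3α-OTIPS | C=C(C)[C@H]1C[C@@]2(C)[C@H](CC[C@@H](O[Si](C(C)C)(C(C)C)C(C)C)[C@@H]2C)[C@@H](OC(=O)C=C(C)C)C1=O | intermediate
29 | 9β-senecioate, 3α-OH | C=C(C)[C@H]1C[C@@]2(C)[C@H](CC[C@@H](O)[C@@H]2C)[C@@H](OC(=O)C=C(C)C)C1=O | intermediate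
30 | angelic acid, (Z)-2-methylbut-2-enoic acid | C/C=C(/C)C(=O)O | starting material
31 | CNP0375730.2 | C=C(C)[C@H]1C[C@@]2(C)[C@H](CC[C@@H](OC(=O)/C(C)=C\C)[C@@H]2C)[C@@H](OC(=O)C=C(C)C)C1=O | target

Total step count: 20. Longest linear sequence: 20 steps, from 1.

Steps most likely to fail

Step 9. The ester-endo, trans-fused mode may compete with the ester-exo mode, which would invert C4 and C5 relative to C9. A slow cycloaddition may also be outrun by thermal decay of the dienol ether.
- **Idea of the fallback:** the dienophile geometry is switched, so that the cis-fused mode becomes the ester-endo one, and C4 is corrected afterwards by equilibration.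
- **From 9 to the (Z)-enoate:** the fallback sets out from ketone 9. Kinetic enolisation with LiN(i-Pr)2 and trapping with ClP(O)(OEt)2 gives the enol phosphate F1. More LiN(i-Pr)2 eliminates it in the same flask to the terminal alkyne F2. n-BuLi followed by ClCO2Me gives the ynoate F3. Syn addition of Me2CuLi at −78 °C and protonation gives the (Z)-β-methyl enoate F4, in which tether and ester are cis.
- **To the triene:** cross-metathesis with 12 as in step 7 gives the enal F5, and silylation as in step 8 gives the (Z)-enoate triene F6.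
- **Cycloaddition and correction at C4:** on heating F6, the equatorial methyl group and the secondary-orbital preference of the ester point to the same tether-endo transition state. This should give the 4-epi adduct F7 (4α-ester, all other centres as in 15). Hydrogenation as in step 10 gives the saturated 4α-ester F8. NaOMe in MeOH then moves the axial ester to the equatorial 4β position, silyloxide being a poor leaving group, and the route is rejoined at 16.

Step 16. Proton loss from C7 instead of from a methyl group would shift the new double bond into conjugation with the ketone.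
- **Idea of the fallback:** the conjugated isomer is accepted and then deconjugated.
- **Sequence:** the fallback sets out from 24. MsCl and Et3N give the tertiary mesylate F9, which DBU eliminates in the same flask to the isopropylidene ketone F10. KOt-Bu in t-BuOH–THF forms the extended potassium dienolate F11 by γ-deprotonation. Inverse quench into cold aqueous AcOH protonates it kinetically at C7.
- **Return:** the equatorial 7β epimer is the more stable β,γ-isomer, so brief contact with Et3N would level any 7α epimer, and the route is rejoined at 25.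

Step 6. Olefination of a methyl ketone may show poor E/Z discrimination, with loss of material on separation.
- **Idea of the fallback:** olefination is replaced by a stereospecific syn carbometalation.
- **Sequence:** the fallback sets out from 9 and passes through the enol phosphate F1 and the terminal alkyne F2 as above. Zirconium-catalysed carboalumination with Me3Al and (C5H5)2ZrCl2 in CH2Cl2 adds methyl and aluminium to the same side and gives the (E)-alkenylalane F12.
- **Return:** trapping with ClCO2Me proceeds with retention, and the route is rejoined at 11.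

Further compounds
F1 | step 9 | diethyl 4-{2-[(1R)-1-[(4-methoxybenzyl)oxy]but-3-en-1-yl]-1,3-dioxolan-2-yl}but-1-en-2-yl phosphate | C=C(OP(=O)(OCC)OCC)CCC1(OCCO1)[C@H](OCc1ccc(OC)cc1)CC=C
F2 | step 9 | 2-(but-3-yn-1-yl)-2-[(1R)-1-[(4-methoxybenzyl)oxy]but-3-en-1-yl]-1,3-dioxolane | C#CCCC1(OCCO1)[C@H](OCc1ccc(OC)cc1)CC=C
F3 | step 9 | methyl 5-{2-[(1R)-1-[(4-methoxybenzyl)oxy]but-3-en-1-yl]-1,3-dioxolan-2-yl}pent-2-ynoate | COC(=O)C#CCCC1(OCCO1)[C@H](OCc1ccc(OC)cc1)CC=C
F4 | step 9 | methyl (2Z)-5-{2-[(1R)-1-[(4-methoxybenzyl)oxy]but-3-en-1-yl]-1,3-dioxolan-2-yl}-3-methylpent-2-enoate | COC(=O)/C=C(/C)CCC1(OCCO1)[C@H](OCc1ccc(OC)cc1)CC=C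
F5 | step 9 | methyl (2Z)-5-{2-[(1R,3E)-1-[(4-methoxybenzyl)oxy]-5-oxopent-3-en-1-yl]-1,3-dioxolan-2-yl}-3-methylpent-2-enoate | COC(=O)/C=C(/C)CCC1(OCCO1)[C@H](OCc1ccc(OC)cc1)C/C=C/C=O
F6 | step 9 | methyl (2Z)-5-{2-[(1R,2E,4E)-1-[(4-methoxybenzyl)oxy]-5-[(triisopropylsilyl)oxy]penta-2,4-dien-1-yl]-1,3-dioxolan-2-yl}-3-methylpent-2-enoate | COC(=O)/C=C(/C)CCC1(OCCO1)[C@H](OCc1ccc(OC)cc1)/C=C/C=C/O[Si](C(C)C)(C(C)C)C(C)C
F7 | step 9 | 4-epimer of 15 (4α-CO2Me) | C1C[C@@]2(C)[C@H](C=C[C@@H](O[Si](C(C)C)(C(C)C)C(C)C)[C@H]2C(=O)OC)[C@@H](OCc3ccc(OC)cc3)C14OCCO4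
F8 | step 9 | 4-epimer of 16 (4α-CO2Me) | C1C[C@@]2(C)[C@H](CC[C@@H](O[Si](C(C)C)(C(C)C)C(C)C)[C@H]2C(=O)OC)[C@@H](OCc3ccc(OC)cc3)C14OCCO4
F9 | step 16 | tertiary methanesulfonate of 24 | CC(C)(OS(C)(=O)=O)[C@H]1C[C@@]2(C)[C@H](CC[C@@H](O[Si](C(C)C)(C(C)C)C(C)C)[C@@H]2C)[C@@H](OCc3ccc(OC)cc3)C1=O
F10 | step 16 | 9β-[(4-methoxybenzyl)oxy]-3α-[(triisopropylsilyl)oxy]-10βH-eremophil-7(11)-en-8-one | CC(C)=C1C[C@@]2(C)[C@H](CC[C@@H](O[Si](C(C)C)(C(C)C)C(C)C)[C@@H]2C)[C@@H](OCc3ccc(OC)cc3)C1=O
F11 | step 16 | potassium 7,11-dien-8-olate of F10 | C=C(C)C=1C[C@@]2(C)[C@H](CC[C@@H](O[Si](C(C)C)(C(C)C)C(C)C)[C@@H]2C)[C@@H](OCc3ccc(OC)cc3)C=1[O-].[K+]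
F12 | step 6 | (E)-alkenyl(dimethyl)alane from F2 (aluminium cis to the new methyl group) | C[Al](C)/C=C(\C)CCC1(OCCO1)[C@H](OCc1ccc(OC)cc1)CC=C
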